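Take a small charge of substrate, set partner beside it, and let a protic impurity stand in the same solution.

| setting | blue | grey | flask |
|---|---|---|---|
| substrate | 0.19 M | 0.29 M | 0.19 M |
| partner | 0.285 M | 0.285 M | 0.285 M |
| protic impurity | 0.19 M | 0.19 M | 0.190 M |
| temperature | 35 °C | 20 °C | 35 °C |
| remark | the very flask that is asked about, followed so far | run made earlier |  |
| time |  |  | 6.0 h |

| run | time / min | product / % |
|---|---|---|
| blue | 30.0 | 6.7 |
| blue | 40.0 | 9.4 |
| blue | 60.0 | 11.7 |
| blue | 90.0 | 14.5 |
| blue | 150 | 14.9 |
| blue | 240 | 16.7 |
| blue | 360 | 18.6 |
| grey | 3.00 | 1.1 |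
| grey | 10.0 | 1.0 |
| grey | 20.0 | 0.6 |
| grey | 30.0 | 0.8 |
| grey | 40.0 | 1.9 |
| grey | 50.0 | 1.6 |
| grey | 60.0 | 3.3 |

(each reading ± 1 percentage point)

- birch: at 6.0 h add partner, 50.0 % of the amount charged, then wait 6.0 h
- ash: at 6.0 h take out 90 % of the product then present, then wait 6.0 h
- oak: change nothing and wait 6.0 h more
- cedar: at 6.0 h raise the temperature by 20 K, then wait 6.0 h

- product that was removed still counts
- the analysis behind the earlier runs scatters by 1 percentage point, standard deviation
- additions bring no volume worth counting

* product, in percent of the substrate first charged, at 6.0 h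
* which option adds most product ("none" when 2 percentage points or less is all one gets) (birch / ash / oak / cedar / none)
* product present, with what was taken out counted in, in percent of the substrate first charged, after birch
* product present, with what was taken out counted in, in percent of the substrate first charged, after ash

Count everything as a fraction of the substrate charge. Use the bench rule first: let each protic impurity take one partner, let each product take one partner, and see what remains. Call partner charge minus impurity charge, over substrate charge, the spare share, 50.0 %. While it stays below one, the rule calls partner the limiting reagent and takes the spare share as the ceiling on product in the blue flask.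

Now hold the readings against it. The last blue reading, 18.6 % at 360 min, is 0.372 of the ceiling, and the readings seem to bend near 90.0 min, at 0.290 of it. So the rule stops here: that reading stands lower than the ceiling, and the subtraction gives a limit, not a pace. Its other border is a spare share of one, where the rule makes substrate limiting, and on the rule's count birch carries the blue flask past it, to 125 %.

My own reckoning commits to little. Take the last reading for now, give or take 1 percentage point, and take the room, spare share less that reading, 31 points, as what the rule allows an option without new partner. The grey run at 20 °C stood lower at 60.0 min than blue did at 60.0 min; it also held more substrate, so two settings differ, but take warmth as the likelier source of pace and choose cedar.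

The forecast gives 18.5 % now and cedar as best, “the best option, though close to birch”, with 33 % after birch and 24 % after ash.

The flask gives 16.8 % now. The best option is cedar, which adds 27 points, less than the room reckoned from the reading; birch ends at 20.1 % and ash at 17.7 %.

    partner + intermediate C ⇌ intermediate E (K = 3.70 M⁻¹, k = 0.0130 M⁻¹ min⁻¹, Ea = 79.0 kJ mol⁻¹, ΔH = −64.0 kJ mol⁻¹)
    partner ⇌ dormant form (K = 5.70, k = 0.0200 min⁻¹, Ea = 93.0 kJ mol⁻¹, ΔH = −53.0 kJ mol⁻¹)
    intermediate B ⇌ intermediate C (K = 6.70, k = 0.0350 min⁻¹, Ea = 92.0 kJ mol⁻¹, ΔH = −47.0 kJ mol⁻¹)
    substrate ⇌ intermediate B (K = 2.20, k = 0.230 min⁻¹, Ea = 84.0 kJ mol⁻¹, ΔH = −35.0 kJ mol⁻¹)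
    intermediate A → product (k = 0.0270 min⁻¹, Ea = 85.0 kJ mol⁻¹)
    substrate + partner → intermediate A (k = 0.110 M⁻¹ min⁻¹, Ea = 73.0 kJ mol⁻¹)
    intermediate C ⇌ intermediate D (K = 1.90, k = 0.00300 min⁻¹, Ea = 98.0 kJ mol⁻¹, ΔH = −32.0 kJ mol⁻¹)
    partner + protic impurity → quenched reagent (k = 0.370 M⁻¹ min⁻¹, Ea = 48.0 kJ mol⁻¹)
    (constants at 35 °C)

At 35 °C substrate goes to intermediate B with a forward half-life of 3.0 min, faster than its forward half-life to intermediate A with partner as charged, 22.1 min. At 360 min the flask holds 37.1 % intermediate C and 36.1 % intermediate D beside 16.8 % product, which is 0.336 of the flask's spare share. The neighbour kept at 60 °C has 1.93 % of its impurity charge left, so its spare share, counting the impurity spent, is 51.9 %, and it holds 51.6 % product with 0.0880 % of its partner charge remaining.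

(The data were computed from invented constants; scatter was added.)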